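The strategy rests on the fully substituted benzene ring of the chromene (C4a, C5, C6, C7, C8, C8a). Oxygen on C5, C7 and C8a alternates with carbon on C4a, C6 and C8, and the three oxygens are all different (5-OH, 7-OH, pyran O1).
Endgame: both phenols are released from MOM ethers, and the C6–benzoyl bond is cut to a C6 aryllithium held between two OMOM groups plus N-methoxy-N-methylbenzamide.
The 2,2-dimethyl-2H-pyran ring (bonds O1–C2 and C4–C4a) is cut to prenal and a phenol that has one free OH and one free ortho carbon.
That phenol is cut at C8–C8a, C6–C7 and C4a–C8a into 3-(methoxymethoxy)cyclobutenone (C8a with O1, C6, C5 with its oxygen, C4a) and a prenyl triisopropylsiloxyalkyne (C8, C7 with its oxygen), so each oxygen arrives with its own label (H, MOM, TIPS).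
Ring order: benzene ring first (benzannulation), pyran ring second (oxa-6π closure). The phenyl ring comes in ready-made with the benzoyl group.

Key step: step 3

Remark on the chemistry: cyclobutane-1,3-dione is taken as a purchasable solid that reacts through its strongly acidic enol tautomer, 3-hydroxycyclobut-2-en-1-one.

Step 1
Reactants: 1 ethyl 4-methylpent-3-enoate; 2 dibromomethane
Product: 6 5-methyl-1-(triisopropylsilyloxy)hex-4-en-1-yne (prenyl siloxyalkyne), via dibromomethyllithium 3 (not isolated), via lithium dibromoenolate 4 (not isolated), via lithium ynolate 5 (not isolated)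
Conditions: 2, lithium 2,2,6,6-tetramethylpiperidide (LiTMP), THF, −78 °C; add 1; LiN(SiMe3)2, −78 °C; n-BuLi, −78 → 0 °C; TIPSOTf, −78 → 0 °C; pentane, cold aq NaHCO3; used within a day
Reagents that add atoms: triisopropylsilyl trifluoromethanesulfonate (TIPSOTf), CC(C)[Si](C(C)C)(C(C)C)OS(=O)(=O)C(F)(F)F
Why: Kowalski ester homologation stopped at the ynolate stage: at −78 °C carbenoid 3 should add to the ester carbonyl faster than it removes the allylic α-hydrogen, LiN(SiMe3)2 turns the released dibromoketone into enolate 4, bromine–lithium exchange and loss of LiBr with 1,2-shift of the prenyl CH2 give ynolate 5, and the bulky silyl triflate is taken up on oxygen rather than on carbon.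

Step 2
Reactants: 7 cyclobutane-1,3-dione
Product: 8 3-(methoxymethoxy)cyclobut-2-en-1-one
Conditions: MOMCl (1.1 equiv), iPr2NEt (1.2 equiv), CH2Cl2, 0 °C; cold aq NaHCO3 wash, short plug of Et3N-deactivated silica
Reagents that add atoms: chloromethyl methyl ether (MOMCl), COCCl
Why: O-alkylation of a vinylogous acid: the enol of 7 is fully deprotonated by the amine, and the hard oxocarbenium-type electrophile MOMCl should be captured at the enolate oxygen to give the vinylogous ester.

Step 3
Reactants: 6 5-methyl-1-(triisopropylsilyloxy)hex-4-en-1-yne; 8 3-(methoxymethoxy)cyclobut-2-en-1-one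
Product: 13 5-(methoxymethoxy)-2-(3-methylbut-2-enyl)-3-(triisopropylsilyloxy)phenol, via vinylketene 9 (not isolated), via vinylcyclobutenone 10 (not isolated), via dienylketene 11 (not isolated), via cyclohexadienone 12 (not isolated)
Conditions: 6 (1.3 equiv), toluene, 105 °C, Ar, base-washed glassware; 8 added over 2 h; then 105 °C until 8 is consumed
Reagents that add atoms: none
Why: Danheiser benzannulation: heating should open 8 by a strain-releasing 4π electrocyclic cleavage of its C1–C4 bond to vinylketene 9, the ketene C=C of 9 adds alkyne 6 in a [2+2] cycloaddition to give vinylcyclobutenone 10, and a second, reversible 4π opening turns 10 into dienylketene 11. The benzene ring is closed by a 6π electrocyclization of the (3E) isomer of 11, which joins the former CH2 carbon (C4) of 8 to the ketene carbonyl carbon and gives dienone 12, and enolization of 12 to phenol 13 makes the sequence irreversible. The closest known reaction type is the thermal benzannulation of 3-alkylcyclobutenones with triisopropylsiloxyalkynes to resorcinol monosilyl ethers; the oxygen on C3 of 8 is the one departure, and since every such cascade already passes through a 3-siloxycyclobutenone like 10 that opens in this temperature range, opening of vinylogous ester 8 near 105 °C is a reasonable expectation. The selectivity needed is the regiochemistry of the [2+2] step, and the polarization of 6 secures it: the nucleophilic prenyl-bearing carbon bonds to the electrophilic ketene carbonyl carbon and the siloxy-bearing carbon to the ketene α-carbon, which places the free OH and OTIPS on either side of the prenyl group and OMOM para to it. Chemoselectivity for the alkyne over the prenyl alkene follows from the much higher nucleophilicity of the ynol ether, and slow addition of 8 to an excess of 6 keeps the ketene concentration low so that neither phenol 13 nor a second ketene intercepts it. No stereocentre is created in 13; the one at C4 of 10 is erased in the next ring opening.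

Step 4
Reactants: 13 5-(methoxymethoxy)-2-(3-methylbut-2-enyl)-3-(triisopropylsilyloxy)phenol; 14 3-methylbut-2-enal (prenal)
Product: 17 5-(methoxymethoxy)-2,2-dimethyl-8-(3-methylbut-2-enyl)-7-(triisopropylsilyloxy)-2H-chromene, via benzodioxaborin 15 (not isolated), via ortho-quinone methide 16 (not isolated)
Conditions: 14 (1.5 equiv), PhB(OH)2 (1 equiv), EtCO2H (0.3 equiv), toluene, reflux, Dean–Stark trap
Reagents that add atoms: none
Why: Boronic-acid-templated ortho-hydroxyalkylation followed by oxa-6π electrocyclization: the aryl borate delivers prenal to the only free ortho carbon of 13 to give dioxaborin 15, which fragments on heating to quinone methide 16, and 16 closes to the 2,2-dimethyl-2H-pyran, the weak carboxylic acid being too mild to disturb the MOM ether, the TIPS ether or the prenyl group.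

Step 5
Reactants: 17 5-(methoxymethoxy)-2,2-dimethyl-8-(3-methylbut-2-enyl)-7-(triisopropylsilyloxy)-2H-chromene
Product: 18 5-(methoxymethoxy)-2,2-dimethyl-8-(3-methylbut-2-enyl)-2H-chromen-7-ol
Conditions: Bu4NF (1.1 equiv), AcOH (1.1 equiv), THF, 0 °C
Reagents that add atoms: none
Why: Fluoride-mediated cleavage of an aryl silyl ether: formation of the strong Si–F bond expels the phenoxide, which the acetic acid buffer protonates at once, while the MOM acetal, the chromene and the prenyl alkene do not react with fluoride.

Step 6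
Reactants: 18 5-(methoxymethoxy)-2,2-dimethyl-8-(3-methylbut-2-enyl)-2H-chromen-7-ol
Product: 19 5,7-bis(methoxymethoxy)-2,2-dimethyl-8-(3-methylbut-2-enyl)-2H-chromene
Conditions: MOMCl (1.5 equiv), iPr2NEt (2 equiv), CH2Cl2, 0 °C → rt
Reagents that add atoms: chloromethyl methyl ether (MOMCl), COCCl
Why: Base-mediated O-alkylation (MOM protection) of the only free phenol; exchanging TIPS for MOM gives C6 a second coordinating neighbour for lithiation and removes a silyl group that could shift from oxygen to an adjacent carbanion.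

Step 7
Reactants: 19 5,7-bis(methoxymethoxy)-2,2-dimethyl-8-(3-methylbut-2-enyl)-2H-chromene; 20 N-methoxy-N-methylbenzamide
Product: 23 [5,7-bis(methoxymethoxy)-2,2-dimethyl-8-(3-methylbut-2-enyl)-2H-chromen-6-yl](phenyl)methanone, via aryllithium 21 (not isolated), via tetrahedral adduct 22 (not isolated)
Conditions: n-BuLi (1.15 equiv), THF, −78 → 0 °C; −78 °C, 20 (1.3 equiv), → rt; sat. aq NH4Cl
Reagents that add atoms: none
Why: Directed ortho-metalation followed by Weinreb ketone synthesis: C6–H is the only aromatic hydrogen and lies between two chelating OMOM groups, so complex-induced deprotonation there should outrun removal of the benzylic-allylic or vinylic hydrogens, and chelated adduct 22 holds until the quench so that no second addition takes place.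

Step 8
Reactants: 23 [5,7-bis(methoxymethoxy)-2,2-dimethyl-8-(3-methylbut-2-enyl)-2H-chromen-6-yl](phenyl)methanone
Product: 24 6-benzoyl-5,7-dihydroxy-2,2-dimethyl-8-(3-methylbut-2-enyl)-2H-chromene (target)
Conditions: 3 M aq HCl (cat.), MeOH, rt
Reagents that add atoms: none
Why: Acid-catalysed transacetalization of both aryl MOM ethers to dimethoxymethane; each freed phenol is held in a hydrogen bond to the benzoyl carbonyl, and dilute acid at room temperature should stay below the threshold for addition of the 7-OH to the prenyl alkene or for protonation of the chromene alkene.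

Compound list
1 | ethyl 4-methylpent-3-enoate | CCOC(=O)CC=C(C)C | starting material
2 | dibromomethane | BrCBr | starting material
3 | dibromomethyllithium | [Li]C(Br)Br | intermediate
4 | lithium 1,1-dibromo-5-methylhexa-1,4-dien-2-olate | CC(C)=CCC([O-])=C(Br)Br.[Li+] | intermediate
5 | lithium 5-methylhex-4-en-1-yn-1-olate (ynolate) | CC(C)=CCC#C[O-].[Li+] | intermediate
6 | 5-methyl-1-(triisopropylsilyloxy)hex-4-en-1-yne | CC(C)=CCC#CO[Si](C(C)C)(C(C)C)C(C)C | intermediate
7 | cyclobutane-1,3-dione | O=C1CC(=O)C1 | starting material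
8 | 3-(methoxymethoxy)cyclobut-2-en-1-one | COCOC1=CC(=O)C1 | intermediate
9 | 3-(methoxymethoxy)buta-1,3-dien-1-one (vinylketene) | C=C(OCOC)C=C=O | intermediate
10 | 4-[1-(methoxymethoxy)ethenyl]-2-(3-methylbut-2-enyl)-3-(triisopropylsilyloxy)cyclobut-2-en-1-one (racemic) | CC(C)=CCC1=C(O[Si](C(C)C)(C(C)C)C(C)C)C(C(=C)OCOC)C1=O | intermediate
11 | (3E)-5-(methoxymethoxy)-2-(3-methylbut-2-enyl)-3-(triisopropylsilyloxy)hexa-1,3,5-trien-1-one (dienylketene) | CC(C)=CCC(=C=O)/C(O[Si](C(C)C)(C(C)C)C(C)C)=C\C(=C)OCOC | intermediate
12 | 5-(methoxymethoxy)-2-(3-methylbut-2-enyl)-3-(triisopropylsilyloxy)cyclohexa-2,4-dien-1-one | CC(C)=CCC1=C(O[Si](C(C)C)(C(C)C)C(C)C)C=C(OCOC)CC1=O | intermediate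
13 | 5-(methoxymethoxy)-2-(3-methylbut-2-enyl)-3-(triisopropylsilyloxy)phenol | CC(C)=CCc1c(O)cc(OCOC)cc1O[Si](C(C)C)(C(C)C)C(C)C | intermediate
14 | 3-methylbut-2-enal (prenal) | CC(C)=CC=O | starting material
15 | 5-(methoxymethoxy)-8-(3-methylbut-2-enyl)-4-(2-methylprop-1-enyl)-2-phenyl-7-(triisopropylsilyloxy)-4H-1,3,2-benzodioxaborinine (racemic) | CC(C)=CCc1c(O[Si](C(C)C)(C(C)C)C(C)C)cc(OCOC)c2c1OB(c3ccccc3)OC2C=C(C)C | intermediate
16 | (6Z)-5-(methoxymethoxy)-2-(3-methylbut-2-enyl)-6-(3-methylbut-2-enylidene)-3-(triisopropylsilyloxy)cyclohexa-2,4-dien-1-one | CC(C)=CCC1=C(O[Si](C(C)C)(C(C)C)C(C)C)C=C(OCOC)/C(=C/C=C(C)C)C1=O | intermediate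
17 | 5-(methoxymethoxy)-2,2-dimethyl-8-(3-methylbut-2-enyl)-7-(triisopropylsilyloxy)-2H-chromene | CC(C)=CCc1c(O[Si](C(C)C)(C(C)C)C(C)C)cc(OCOC)c2c1OC(C)(C)C=C2 | intermediate
18 | 5-(methoxymethoxy)-2,2-dimethyl-8-(3-methylbut-2-enyl)-2H-chromen-7-ol | CC(C)=CCc1c(O)cc(OCOC)c2c1OC(C)(C)C=C2 | intermediate
19 | 5,7-bis(methoxymethoxy)-2,2-dimethyl-8-(3-methylbut-2-enyl)-2H-chromene | CC(C)=CCc1c(OCOC)cc(OCOC)c2c1OC(C)(C)C=C2 | intermediate
20 | N-methoxy-N-methylbenzamide | CON(C)C(=O)c1ccccc1 | starting material
21 | [5,7-bis(methoxymethoxy)-2,2-dimethyl-8-(3-methylbut-2-enyl)-2H-chromen-6-yl]lithium | CC(C)=CCc1c(OCOC)c([Li])c(OCOC)c2c1OC(C)(C)C=C2 | intermediate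
22 | lithium [5,7-bis(methoxymethoxy)-2,2-dimethyl-8-(3-methylbut-2-enyl)-2H-chromen-6-yl][methoxy(methyl)amino](phenyl)methanolate (racemic) | CC(C)=CCc1c(OCOC)c(C([O-])(N(C)OC)c3ccccc3)c(OCOC)c2c1OC(C)(C)C=C2.[Li+] | intermediate
23 | [5,7-bis(methoxymethoxy)-2,2-dimethyl-8-(3-methylbut-2-enyl)-2H-chromen-6-yl](phenyl)methanone | CC(C)=CCc1c(OCOC)c(C(=O)c2ccccc2)c(OCOC)c2c1OC(C)(C)C=C2 | intermediate
24 | 6-benzoyl-5,7-dihydroxy-2,2-dimethyl-8-(3-methylbut-2-enyl)-2H-chromene | CC(C)=CCc1c(O)c(C(=O)c2ccccc2)c(O)c2c1OC(C)(C)C=C2 | target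

Total step count: 8. Longest linear sequence: 7 (steps 1, 3, 4, 5, 6, 7, 8; the branch through step 2 is equally long).

Steps most likely to fail

First, step 3.
- What may go wrong: vinylogous ester resonance may slow the first 4π opening. The thermal silyl shift of the ynol ether and the loss of the acetal group from the four-membered ring could then win.
- Fallback: it sets out from 6 and comes back to the route at 19. It makes the oxygenated vinylketene at room temperature by a photochemical Wolff rearrangement instead of by ring opening. Bought butane-2,3-dione is converted (TIPSOTf, Et3N, CH2Cl2, 0 °C) into 3-(triisopropylsilyloxy)but-3-en-2-one F1. Its methyl ketone is trifluoroacetylated (LiN(SiMe3)2, CF3CO2CH2CF3, THF, −78 °C) to 1,1,1-trifluoro-5-(triisopropylsilyloxy)hex-5-ene-2,4-dione F2. Detrifluoroacetylative diazo transfer (MsN3, Et3N, H2O, MeCN) then gives 1-diazo-3-(triisopropylsilyloxy)but-3-en-2-one F3. Irradiation of F3 together with 6 (254 nm, CH2Cl2, rt) should release 3-(triisopropylsilyloxy)buta-1,3-dien-1-one F4, which enters the same cascade. Warming to 80 °C in toluene completes it to 2-(3-methylbut-2-enyl)-3,5-bis(triisopropylsilyloxy)phenol F5. The conditions of step 4 give 2,2-dimethyl-8-(3-methylbut-2-enyl)-5,7-bis(triisopropylsilyloxy)-2H-chromene F6. Bu4NF removes both silyl groups to give 2,2-dimethyl-8-(3-methylbut-2-enyl)-2H-chromene-5,7-diol F7, and double alkylation (MOMCl, iPr2NEt) gives 19.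

Second, step 1.
- What may go wrong: the α-hydrogens of the β,γ-unsaturated ester are unusually acidic, so proton transfer to the carbenoid or the amide base may compete with carbonyl addition. The strongly basic medium may also move the skipped double bond.
- Fallback: it sets out from 1 and comes back to the route at 5. It replaces the carbenoid rearrangement by oxidation of an acetylide. Ester 1 is reduced (i-Bu2AlH, CH2Cl2, −78 °C) to 4-methylpent-3-enal F8, which is used crude to avoid alkene migration. Corey–Fuchs olefination (CBr4, PPh3, CH2Cl2, 0 °C) converts it into 1,1-dibromo-5-methylhexa-1,4-diene F9. Treatment with n-BuLi (2 equiv, THF, −78 °C) gives (5-methylhex-4-en-1-yn-1-yl)lithium F10. This is oxidized in the same flask by lithium tert-butyl peroxide (t-BuOOH, LiN(SiMe3)2, THF, −78 → 0 °C) to ynolate 5, and silylation as in step 1 gives 6.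

Third, step 7.
- What may go wrong: the carbanion sits on a hexasubstituted ring, so its addition to the amide may be slow. Proton transfer from the benzylic-allylic CH2 or base-induced breakdown of the N-methoxy amide could then compete.
- Fallback: it sets out from 21 and comes back to the route at 23. It uses a small, highly electrophilic aldehyde and adjusts the oxidation level afterwards. Aryllithium 21 is quenched at −78 °C by benzaldehyde to give racemic [5,7-bis(methoxymethoxy)-2,2-dimethyl-8-(3-methylbut-2-enyl)-2H-chromen-6-yl](phenyl)methanol F11. This doubly benzylic alcohol is oxidized by MnO2 (CH2Cl2, rt) or Dess–Martin periodinane to 23.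

Further compounds
F1 | step 3 | 3-(triisopropylsilyloxy)but-3-en-2-one | CC(=O)C(=C)O[Si](C(C)C)(C(C)C)C(C)C
F2 | step 3 | 1,1,1-trifluoro-5-(triisopropylsilyloxy)hex-5-ene-2,4-dione | C=C(O[Si](C(C)C)(C(C)C)C(C)C)C(=O)CC(=O)C(F)(F)F
F3 | step 3 | 1-diazo-3-(triisopropylsilyloxy)but-3-en-2-one | C=C(O[Si](C(C)C)(C(C)C)C(C)C)C(=O)C=[N+]=[N-]
F4 | step 3 | 3-(triisopropylsilyloxy)buta-1,3-dien-1-one | C=C(O[Si](C(C)C)(C(C)C)C(C)C)C=C=O
F5 | step 3 | 2-(3-methylbut-2-enyl)-3,5-bis(triisopropylsilyloxy)phenol | CC(C)=CCc1c(O)cc(O[Si](C(C)C)(C(C)C)C(C)C)cc1O[Si](C(C)C)(C(C)C)C(C)C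
F6 | step 3 | 2,2-dimethyl-8-(3-methylbut-2-enyl)-5,7-bis(triisopropylsilyloxy)-2H-chromene | CC(C)=CCc1c(O[Si](C(C)C)(C(C)C)C(C)C)cc(O[Si](C(C)C)(C(C)C)C(C)C)c2c1OC(C)(C)C=C2
F7 | step 3 | 2,2-dimethyl-8-(3-methylbut-2-enyl)-2H-chromene-5,7-diol | CC(C)=CCc1c(O)cc(O)c2c1OC(C)(C)C=C2
F8 | step 1 | 4-methylpent-3-enal | CC(C)=CCC=O
F9 | step 1 | 1,1-dibromo-5-methylhexa-1,4-diene | CC(C)=CCC=C(Br)Br
F10 | step 1 | (5-methylhex-4-en-1-yn-1-yl)lithium | CC(C)=CCC#C[Li]
F11 | step 7 | [5,7-bis(methoxymethoxy)-2,2-dimethyl-8-(3-methylbut-2-enyl)-2H-chromen-6-yl](phenyl)methanol (racemic) | CC(C)=CCc1c(OCOC)c(C(O)c3ccccc3)c(OCOC)c2c1OC(C)(C)C=C2
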